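## Retrosynthetic overview

1. The target comes from an (R)-allylic alcohol (mesylate, then H2O2 with inversion, then desilylation). That alcohol comes from a lactol opened by isopropenylmagnesium bromide, then MnO2 and CBS reduction. The lactol comes from a B-alkyl Suzuki–Miyaura union of a bicyclic enol triflate (right half) with a vinyl-bearing oxepane–cyclohexane diol (left half).
2. Key disconnection: the cyclohexene ring is closed between the ring CH2 next to the carbinol and the carbinol carbon, by intramolecular vinylogous Mukaiyama addition of a tigloyl-derived silyl dienol ether to a cyclic oxocarbenium ion.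
3. Enabling feature: the carbinol carbon and the hydroperoxide-bearing carbon are 1,5-related through the quaternary ring carbon, and the carbinol oxygen is cis to that three-carbon arm. Both carbons can therefore be the two acetal carbons of one temporary 2,6-dimethoxyoxane that becomes cis-fused on closure. The ring-alkene carbon beside the quaternary carbon is carried as a ketone that can enolize only towards the future ring CH2 (its γ-carbon).
4. The quaternary carbon comes from geraniol (Sharpless epoxidation, then Lewis-acid 1,2-shift of the silyloxymethyl group). The left half comes from geranyl bromide (Shi bis-epoxidation, then one epoxide-opening cascade).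
5. Ring order: temporary oxane (step 7), cyclohexenone (step 9), oxepane and cyclohexanone together (step 15), oxane opened (steps 18 and 19).

Key step: step 9

Assumption: read from the SMILES, the ring carbinol is (R), the quaternary ring carbon (S) and the carbinol oxygen is cis to the hydroperoxide-bearing arm; the enantiomer of the D-fructose-derived Shi ketone is taken as available.

## Route

Step 1
Reactants: 1 geraniol
Product: 2 (2R,3R)-2,3-epoxygeraniol
Conditions: Ti(OiPr)4 (5 mol %), D-(−)-diethyl tartrate (6 mol %), t-BuOOH, 4 Å MS, CH2Cl2, −20 °C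
Reagents that add atoms: tert-butyl hydroperoxide, CC(C)(C)OO
Why: Sharpless asymmetric epoxidation of the allylic alcohol, in which the titanium D-tartrate complex delivers oxygen to the face that gives the (2R,3R)-epoxide and leaves the remote trisubstituted alkene untouched.

Step 2
Reactants: 2 (2R,3R)-2,3-epoxygeraniol
Product: 3 tert-butyldimethylsilyl ether of 2
Conditions: t-BuMe2SiCl, imidazole, DMF, 0 °C → rt
Reagents that add atoms: tert-butyldimethylsilyl chloride, CC(C)(C)[Si](C)(C)Cl
Why: Standard silylation of a primary alcohol, which installs the silyloxymethyl group that has to migrate in step 3.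

Step 3
Reactants: 3 tert-butyldimethylsilyl ether of 2
Product: 4 (2R)-2-{[tert-butyl(dimethyl)silyl]oxymethyl}-2,6-dimethylhept-5-enal
Conditions: MeAl(OAr)2 (Ar = 4-bromo-2,6-di-tert-butylphenyl; 2 equiv, from AlMe3 and ArOH), CH2Cl2, −78 °C
Reagents that add atoms: none
Why: Lewis-acid-promoted semipinacol-type rearrangement of a 2,3-epoxy silyl ether, in which the bulky aluminium reagent opens the epoxide at the tertiary carbon and the silyloxymethyl group migrates anti to the leaving oxygen, so the epoxide configuration is transferred with inversion to the new (R)-quaternary carbon.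

Step 4
Reactants: 4 (2R)-2-{[tert-butyl(dimethyl)silyl]oxymethyl}-2,6-dimethylhept-5-enal; 5 (E)-2-bromobut-2-ene
Product: 7 (2E,5R)-5-{[tert-butyl(dimethyl)silyl]oxymethyl}-3,5,9-trimethyldeca-2,8-dien-4-ol (both C4 epimers), via (Z)-but-2-en-2-yllithium 6 (not isolated)
Conditions: 5, t-BuLi (2 equiv), Et2O, −78 °C; then 4, −78 °C; aq. NH4Cl
Reagents that add atoms: none
Why: Bromine–lithium exchange with retention of alkene geometry followed by 1,2-addition of the alkenyllithium to the non-enolizable aldehyde, the new carbinol centre being formed without control because it is erased in step 6.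

Step 5
Reactants: 7 (2E,5R)-5-{[tert-butyl(dimethyl)silyl]oxymethyl}-3,5,9-trimethyldeca-2,8-dien-4-ol
Product: 8 (2E,5R)-5-(hydroxymethyl)-3,5,9-trimethyldeca-2,8-dien-4-ol (both C4 epimers)
Conditions: Bu4NF, THF, 0 °C → rt
Reagents that add atoms: none
Why: Fluoride-mediated desilylation, carried out before any base-sensitive carbonyl group is present.

Step 6
Reactants: 8 (2E,5R)-5-(hydroxymethyl)-3,5,9-trimethyldeca-2,8-dien-4-ol
Product: 9 (2R,4E)-2,4-dimethyl-2-(4-methylpent-3-en-1-yl)-3-oxohex-4-enal
Conditions: Dess–Martin periodinane (3 equiv), NaHCO3, CH2Cl2, 0 °C → rt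
Reagents that add atoms: none
Why: Dess–Martin oxidation of both hydroxyls under buffered non-basic conditions should give the non-enolizable 2,2-disubstituted 3-oxo aldehyde without retro-aldol cleavage or deformylation.

Step 7
Reactants: 9 (2R,4E)-2,4-dimethyl-2-(4-methylpent-3-en-1-yl)-3-oxohex-4-enal
Product: 11 (3R)-2,6-dimethoxy-3-methyl-3-[(2E)-2-methylbut-2-enoyl]oxane (mixture of acetal epimers), via keto dialdehyde 10 (not isolated)
Conditions: O3, CH2Cl2–MeOH, −78 °C (Sudan Red 7B end-point); Me2S, −78 °C → rt; then PPTS (cat.), MeOH, 3 Å MS, rt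
Reagents that add atoms: ozone, [O-][O+]=O; methanol, CO
Why: Ozonolysis selects the electron-rich trisubstituted alkene over the conjugated enone, and acid-catalysed acetalization then closes the 1,5-dialdehyde to the 2,6-dimethoxyoxane that serves as the temporary ring.

Step 8
Reactants: 11 (3R)-2,6-dimethoxy-3-methyl-3-[(2E)-2-methylbut-2-enoyl]oxane
Product: 12 tert-butyl({(1E)-1-[(3S)-2,6-dimethoxy-3-methyloxan-3-yl]-2-methylbuta-1,3-dien-1-yl}oxy)dimethylsilane
Conditions: KN(SiMe3)2, t-BuMe2SiCl, THF–DMPU, −78 °C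
Reagents that add atoms: tert-butyldimethylsilyl chloride, CC(C)(C)[Si](C)(C)Cl
Why: γ-Deprotonation and O-silylation (silyl dienol ether formation) of a ketone that has no α′-hydrogen, taking place from the s-trans enone conformer that keeps the quaternary carbon away from the α-methyl group and so placing the vinyl group cis to the quaternary carbon, while the acetals are inert to the base.

Step 9
Reactants: 12 tert-butyl({(1E)-1-[(3S)-2,6-dimethoxy-3-methyloxan-3-yl]-2-methylbuta-1,3-dien-1-yl}oxy)dimethylsilane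
Product: 13 (4aR,8aR)-2-methoxy-4a,6-dimethyl-2,3,4,4a,8,8a-hexahydro-5H-chromen-5-one (cis-fused, both anomers at C2)
Conditions: Me3SiOTf (0.3 equiv), 2,6-di-tert-butyl-4-methylpyridine (0.5 equiv), CH2Cl2 (0.01 M), −78 → −40 °C; Et3N quench
Reagents that add atoms: none
Why: The silyl triflate ionizes either anomeric methoxy group reversibly, and the oxocarbenium ion at the acetal carbon next to the quaternary carbon is attacked by the terminal CH2 (γ-carbon) of the 2-silyloxy-1,3-diene, after which loss of the silyl group leaves the α-methyl enone; the closest known reaction type is the vinylogous Mukaiyama addition of silyl dienol ethers to acetals, used here intramolecularly. The cyclohexenone ring closes in the 6-exo-trig mode with respect to the C=O+ bond, with the enol double bond inside the new ring (6-enolendo). The new carbinol stereocentre is controlled by the quaternary carbon through the temporary oxane: chair-like axial attack on the half-chair oxocarbenium ion by an arm held on the adjacent carbon should give the cis-fused bicycle, which places the ring oxygen cis to the three-carbon arm as in the target. The step needs γ- over α-attack, reaction at the proximal rather than the distal acetal carbon, and the cis face. Ring size secures the first two, because α-attack would need a four-membered ring and the distal ion an eight-membered one, so both revert; the preference for a chair over a twist-boat transition state secures the third. High dilution suppresses intermolecular addition.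

Step 10
Reactants: 13 (4aR,8aR)-2-methoxy-4a,6-dimethyl-2,3,4,4a,8,8a-hexahydro-5H-chromen-5-one
Product: 15 (4aR,8aR)-2-methoxy-4a,6-dimethyl-3,4,4a,7,8,8a-hexahydro-2H-chromen-5-yl trifluoromethanesulfonate, via lithium enolate 14 (not isolated)
Conditions: LiBH(s-Bu)3, THF, −78 °C; then N-(5-chloro-2-pyridyl)bis(trifluoromethanesulfonimide), −78 → 0 °C
Reagents that add atoms: N-(5-chloro-2-pyridyl)bis(trifluoromethanesulfonimide), FC(F)(F)S(=O)(=O)N(c1ccc(Cl)cn1)S(=O)(=O)C(F)(F)F
Why: Conjugate reduction of a 2-methylcyclohex-2-enone that has no β-substituent gives the tetrasubstituted enolate regiospecifically, and O-triflation (enol triflate formation) fixes the position of the future ring alkene.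

Step 11
Reactants: 16 N-methoxy-N-methylacetamide; 17 geranyl bromide
Product: 19 (4E)-N-methoxy-N,5,9-trimethyldeca-4,8-dienamide, via amide lithium enolate 18 (not isolated)
Conditions: LiN(iPr)2, THF, −78 °C; then 17, −78 → −20 °C
Reagents that add atoms: none
Why: SN2 alkylation of the amide enolate with a reactive allylic bromide, which keeps the (E)-alkene geometry of the geranyl unit.

Step 12
Reactants: 19 (4E)-N-methoxy-N,5,9-trimethyldeca-4,8-dienamide
Product: 20 3-[(2S,3S)-3-{2-[(2S)-3,3-dimethyloxiran-2-yl]ethyl}-3-methyloxiran-2-yl]-N-methoxy-N-methylpropanamide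
Conditions: enantiomer of the D-fructose-derived Shi ketone (0.6 equiv), KHSO5 (as 2KHSO5·KHSO4·K2SO4), K2CO3, Bu4NHSO4, MeCN–CH2(OMe)2–aq. Na2B4O7 buffer, 0 °C
Reagents that add atoms: potassium peroxymonosulfate, [K+].[O-]S(=O)(=O)OO
Why: Shi epoxidation, in which the chiral dioxirane attacks both trisubstituted alkenes in the same sense under catalyst control to set the three (S)-configured epoxide carbons that carry hydrogen or methyl.

Step 13
Reactants: 20 diepoxy amide
Product: 21 1-[(2S,3S)-3-{2-[(2S)-3,3-dimethyloxiran-2-yl]ethyl}-3-methyloxiran-2-yl]hex-5-en-3-one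
Conditions: CH2=CHCH2MgBr, THF, −78 °C; pH 7 buffer
Reagents that add atoms: allylmagnesium bromide, C=CC[Mg]Br
Why: Weinreb ketone synthesis, in which the chelated tetrahedral intermediate prevents over-addition and the hindered epoxides are not opened at −78 °C.

Step 14
Reactants: 21 diepoxy allyl ketone
Product: 22 tert-butyl({(3Z)-1-[(2S,3S)-3-{2-[(2S)-3,3-dimethyloxiran-2-yl]ethyl}-3-methyloxiran-2-yl]hexa-3,5-dien-3-yl}oxy)dimethylsilane
Conditions: KN(SiMe3)2, t-BuMe2SiCl, THF, −78 °C
Reagents that add atoms: tert-butyldimethylsilyl chloride, CC(C)(C)[Si](C)(C)Cl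
Why: Deprotonation at the doubly activated carbon between carbonyl and vinyl and O-silylation (silyl dienol ether formation) give the conjugated dienol ether regioselectively, and the epoxides are inert to the hindered base.

Step 15
Reactants: 22 diepoxy silyl dienol ether
Product: 24 (3S,5aS,6S,9aS)-6-ethenyl-3-hydroxy-2,2,5a-trimethyloctahydro-1-benzoxepin-7(2H)-one (trans-fused), via trimethylsilyl ether 23 (not isolated)
Conditions: Me3SiOTf (1.2 equiv), 2,6-di-tert-butyl-4-methylpyridine, CH2Cl2, −78 °C; then citric acid, MeOH, 0 °C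
Reagents that add atoms: none
Why: Epoxide-opening oxa-/carbacyclization cascade, in which the silylated terminal epoxide is opened at its tertiary carbon by the inner epoxide oxygen (oxepane) and the resulting epoxonium ion is opened with inversion at its tertiary carbon by the α-carbon of the dienol ether through a chair, so the trans ring fusion and three stereocentres are relayed from the epoxides and the vinyl group takes the equatorial position.

Step 16
Reactants: 24 bicyclic vinyl ketone
Product: 25 (3S,5aS,6S,7R,9aS)-6-ethenyl-2,2,5a,7-tetramethyldecahydro-1-benzoxepine-3,7-diol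
Conditions: MeLi, CeCl3, THF, −78 °C
Reagents that add atoms: methyllithium, [Li]C
Why: 1,2-Addition of the weakly basic organocerium reagent, in which axial approach is blocked by the 1,3-diaxial angular methyl group so that methyl enters equatorially and the tertiary hydroxyl becomes axial (7R).

Step 17
Reactants: 25 vinyl diol; 15 enol triflate
Product: 27 (4aS,8aR)-5-{2-[(3S,5aS,6S,7R,9aS)-3,7-dihydroxy-2,2,5a,7-tetramethyldecahydro-1-benzoxepin-6-yl]ethyl}-2-methoxy-4a,6-dimethyl-3,4,4a,7,8,8a-hexahydro-2H-chromene, via B-alkyl-9-BBN adduct 26 (not isolated)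
Conditions: 25, 9-BBN-H (3 equiv), THF, rt; then 15, Pd(dppf)Cl2 (10 mol %), AsPh3, Cs2CO3, DMF–H2O, 50 °C
Reagents that add atoms: none
Why: Anti-Markovnikov hydroboration followed by B-alkyl Suzuki–Miyaura coupling with the enol triflate creates the tetrasubstituted ring alkene, whose position and geometry are fixed by the ring, and forms no stereocentre.

Step 18
Reactants: 27 coupled methyl acetal
Product: 28 corresponding lactol (2-hydroxy in place of 2-methoxy, both anomers)
Conditions: AcOH–THF–H2O (3:1:1), 40 °C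
Reagents that add atoms: water, O
Why: Acid hydrolysis of a 2-methoxyoxane (glycoside-type acetal) under conditions mild enough to spare the tertiary alcohol and the tetrasubstituted alkene.

Step 19
Reactants: 28 lactol
Product: 29 (1R,2S)-3-{2-[(3S,5aS,6S,7R,9aS)-3,7-dihydroxy-2,2,5a,7-tetramethyldecahydro-1-benzoxepin-6-yl]ethyl}-2-(3-hydroxy-4-methylpent-4-en-1-yl)-2,4-dimethylcyclohex-3-en-1-ol (both epimers at the allylic carbinol)
Conditions: CH2=C(CH3)MgBr (excess), THF, 0 °C → rt
Reagents that add atoms: isopropenylmagnesium bromide, C=C(C)[Mg]Br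
Why: Grignard addition to the open hydroxy-aldehyde form of the lactol removes the temporary ring and frees the ring carbinol, the new allylic carbinol being formed without control because it is reset in steps 20 and 22.

Step 20
Reactants: 29 tetraol
Product: 30 5-[(1S,6R)-2-{2-[(3S,5aS,6S,7R,9aS)-3,7-dihydroxy-2,2,5a,7-tetramethyldecahydro-1-benzoxepin-6-yl]ethyl}-6-hydroxy-1,3-dimethylcyclohex-2-en-1-yl]-2-methylpent-1-en-3-one
Conditions: MnO2 (activated, excess), CH2Cl2, rt
Reagents that add atoms: none
Why: Chemoselective allylic oxidation, since MnO2 oxidizes only the allylic alcohol and leaves the two saturated secondary alcohols and the tertiary alcohol untouched.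

Step 21
Reactants: 30 enone triol
Product: 31 bis(triethylsilyl) ether of 30 at the two secondary hydroxyls (tertiary hydroxyl free)
Conditions: Et3SiCl, imidazole, DMAP (cat.), DMF, rt
Reagents that add atoms: chlorotriethylsilane, CC[Si](Cl)(CC)CC
Why: Silylation of the two secondary hydroxyls, which the hindered axial tertiary hydroxyl does not undergo, so that the allylic alcohol made next is the only reactive hydroxyl.

Step 22
Reactants: 31 bis(triethylsilyl) enone
Product: 32 (3R)-allylic alcohol, i.e. 31 with (3R)-3-hydroxy-4-methylpent-4-en-1-yl in place of the enone arm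
Conditions: (S)-2-methyl-CBS-oxazaborolidine (0.5 equiv), catecholborane, toluene, −78 °C
Reagents that add atoms: none
Why: Corey–Bakshi–Shibata reduction under catalyst control, with the isopropenyl group acting as the large and the primary alkyl chain as the small substituent, should give the (R)-alcohol independently of the remote stereocentres.

Step 23
Reactants: 32 (3R)-allylic alcohol
Product: 34 bis(triethylsilyl) ether of the target [(3S)-hydroperoxide], via allylic mesylate 33 (not isolated)
Conditions: Ms2O, Et3N, CH2Cl2, −78 °C; then anhydrous H2O2 in Et2O (excess), −78 → −30 °C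
Reagents that add atoms: hydrogen peroxide, OO
Why: Sulfonate displacement by hydrogen peroxide (SN2) should give the (S)-hydroperoxide with inversion, the chloride-free mesylation and low temperature being chosen to suppress ionization and allylic transposition.

Step 24
Reactants: 34 bis(triethylsilyl) hydroperoxide
Product: 35 target, (1R,2S)-3-{2-[(3S,5aS,6S,7R,9aS)-3,7-dihydroxy-2,2,5a,7-tetramethyldecahydro-1-benzoxepin-6-yl]ethyl}-2-[(3S)-3-hydroperoxy-4-methylpent-4-en-1-yl]-2,4-dimethylcyclohex-3-en-1-ol
Conditions: HF·pyridine, pyridine, THF, 0 °C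
Reagents that add atoms: none
Why: Fluoride-mediated desilylation under buffered mildly acidic conditions, which secondary allylic hydroperoxides tolerate whereas basic fluoride sources would dehydrate them.

## Compound list

1 | geraniol | CC(C)=CCC/C(C)=C/CO | starting material
2 | (2R,3R)-2,3-epoxygeraniol | CC(C)=CCC[C@@]1(C)O[C@@H]1CO | intermediate
3 | tert-butyl{[(2R,3R)-3-methyl-3-(4-methylpent-3-en-1-yl)oxiran-2-yl]methoxy}dimethylsilane | CC(C)=CCC[C@@]1(C)O[C@@H]1CO[Si](C)(C)C(C)(C)C | intermediate
4 | (2R)-2-{[tert-butyl(dimethyl)silyl]oxymethyl}-2,6-dimethylhept-5-enal | O=C[C@@](C)(CO[Si](C)(C)C(C)(C)C)CCC=C(C)C | intermediate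
5 | (E)-2-bromobut-2-ene | C/C=C(\C)Br | starting material
6 | (Z)-but-2-en-2-yllithium | C/C=C(\C)[Li] | intermediate
7 | (2E,5R)-5-{[tert-butyl(dimethyl)silyl]oxymethyl}-3,5,9-trimethyldeca-2,8-dien-4-ol (C4 epimers) | C/C=C(\C)C(O)[C@@](C)(CO[Si](C)(C)C(C)(C)C)CCC=C(C)C | intermediate
8 | (2E,5R)-5-(hydroxymethyl)-3,5,9-trimethyldeca-2,8-dien-4-ol (C4 epimers) | C/C=C(\C)C(O)[C@@](C)(CO)CCC=C(C)C | intermediate
9 | (2R,4E)-2,4-dimethyl-2-(4-methylpent-3-en-1-yl)-3-oxohex-4-enal | C/C=C(\C)C(=O)[C@@](C)(C=O)CCC=C(C)C | intermediate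
10 | (2R,4E)-2,4-dimethyl-3-oxo-2-(3-oxopropyl)hex-4-enal | C/C=C(\C)C(=O)[C@@](C)(C=O)CCC=O | intermediate
11 | (3R)-2,6-dimethoxy-3-methyl-3-[(2E)-2-methylbut-2-enoyl]oxane (acetal epimers) | COC1CC[C@@](C)(C(=O)/C(C)=C/C)C(OC)O1 | intermediate
12 | tert-butyl({(1E)-1-[(3S)-2,6-dimethoxy-3-methyloxan-3-yl]-2-methylbuta-1,3-dien-1-yl}oxy)dimethylsilane | COC1CC[C@@](C)(/C(O[Si](C)(C)C(C)(C)C)=C(/C)C=C)C(OC)O1 | intermediate
13 | (4aR,8aR)-2-methoxy-4a,6-dimethyl-2,3,4,4a,8,8a-hexahydro-5H-chromen-5-one (cis-fused, C2 anomers) | COC1CC[C@@]2(C)C(=O)C(C)=CC[C@H]2O1 | intermediate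
14 | lithium (4aR,8aR)-2-methoxy-4a,6-dimethyl-3,4,4a,7,8,8a-hexahydro-2H-chromen-5-olate | COC1CC[C@@]2(C)C(O[Li])=C(C)CC[C@H]2O1 | intermediate
15 | (4aR,8aR)-2-methoxy-4a,6-dimethyl-3,4,4a,7,8,8a-hexahydro-2H-chromen-5-yl trifluoromethanesulfonate | COC1CC[C@@]2(C)C(OS(=O)(=O)C(F)(F)F)=C(C)CC[C@H]2O1 | intermediate
16 | N-methoxy-N-methylacetamide | CC(=O)N(C)OC | starting material
17 | geranyl bromide | CC(C)=CCC/C(C)=C/CBr | starting material
18 | lithium enolate of N-methoxy-N-methylacetamide | C=C(O[Li])N(C)OC | intermediate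
19 | (4E)-N-methoxy-N,5,9-trimethyldeca-4,8-dienamide | CC(C)=CCC/C(C)=C/CCC(=O)N(C)OC | intermediate
20 | 3-[(2S,3S)-3-{2-[(2S)-3,3-dimethyloxiran-2-yl]ethyl}-3-methyloxiran-2-yl]-N-methoxy-N-methylpropanamide | CON(C)C(=O)CC[C@@H]1O[C@@]1(C)CC[C@@H]1OC1(C)C | intermediate
21 | 1-[(2S,3S)-3-{2-[(2S)-3,3-dimethyloxiran-2-yl]ethyl}-3-methyloxiran-2-yl]hex-5-en-3-one | C=CCC(=O)CC[C@@H]1O[C@@]1(C)CC[C@@H]1OC1(C)C | intermediate
22 | tert-butyl({(3Z)-1-[(2S,3S)-3-{2-[(2S)-3,3-dimethyloxiran-2-yl]ethyl}-3-methyloxiran-2-yl]hexa-3,5-dien-3-yl}oxy)dimethylsilane | C=C/C=C(\O[Si](C)(C)C(C)(C)C)CC[C@@H]1O[C@@]1(C)CC[C@@H]1OC1(C)C | intermediate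
23 | (3S,5aS,6S,9aS)-6-ethenyl-2,2,5a-trimethyl-3-[(trimethylsilyl)oxy]octahydro-1-benzoxepin-7(2H)-one | C=C[C@H]1[C@]2(C)CC[C@H](O[Si](C)(C)C)C(C)(C)O[C@H]2CCC1=O | intermediate
24 | (3S,5aS,6S,9aS)-6-ethenyl-3-hydroxy-2,2,5a-trimethyloctahydro-1-benzoxepin-7(2H)-one | C=C[C@H]1[C@]2(C)CC[C@H](O)C(C)(C)O[C@H]2CCC1=O | intermediate
25 | (3S,5aS,6S,7R,9aS)-6-ethenyl-2,2,5a,7-tetramethyldecahydro-1-benzoxepine-3,7-diol | C=C[C@H]1[C@]2(C)CC[C@H](O)C(C)(C)O[C@H]2CC[C@@]1(C)O | intermediate
26 | B-alkyl-9-BBN adduct of 25 (6-[2-(9-borabicyclo[3.3.1]nonan-9-yl)ethyl]) | B1(CC[C@H]2[C@]3(C)CC[C@H](O)C(C)(C)O[C@H]3CC[C@@]2(C)O)C2CCCC1CCC2 | intermediate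
27 | (4aS,8aR)-5-{2-[(3S,5aS,6S,7R,9aS)-3,7-dihydroxy-2,2,5a,7-tetramethyldecahydro-1-benzoxepin-6-yl]ethyl}-2-methoxy-4a,6-dimethyl-3,4,4a,7,8,8a-hexahydro-2H-chromene (C2 anomers) | COC1CC[C@@]2(C)C(CC[C@H]3[C@]4(C)CC[C@H](O)C(C)(C)O[C@H]4CC[C@@]3(C)O)=C(C)CC[C@H]2O1 | intermediate
28 | lactol of 27 (2-hydroxy in place of 2-methoxy, C2 anomers) | OC1CC[C@@]2(C)C(CC[C@H]3[C@]4(C)CC[C@H](O)C(C)(C)O[C@H]4CC[C@@]3(C)O)=C(C)CC[C@H]2O1 | intermediate
29 | (1R,2S)-3-{2-[(3S,5aS,6S,7R,9aS)-3,7-dihydroxy-2,2,5a,7-tetramethyldecahydro-1-benzoxepin-6-yl]ethyl}-2-(3-hydroxy-4-methylpent-4-en-1-yl)-2,4-dimethylcyclohex-3-en-1-ol (allylic carbinol epimers) | C=C(C)C(O)CC[C@@]1(C)C(CC[C@H]2[C@]3(C)CC[C@H](O)C(C)(C)O[C@H]3CC[C@@]2(C)O)=C(C)CC[C@H]1O | intermediate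
30 | 5-[(1S,6R)-2-{2-[(3S,5aS,6S,7R,9aS)-3,7-dihydroxy-2,2,5a,7-tetramethyldecahydro-1-benzoxepin-6-yl]ethyl}-6-hydroxy-1,3-dimethylcyclohex-2-en-1-yl]-2-methylpent-1-en-3-one | C=C(C)C(=O)CC[C@@]1(C)C(CC[C@H]2[C@]3(C)CC[C@H](O)C(C)(C)O[C@H]3CC[C@@]2(C)O)=C(C)CC[C@H]1O | intermediate
31 | bis(triethylsilyl) ether of 30 (ring carbinol and oxepane carbinol silylated, tertiary hydroxyl free) | C=C(C)C(=O)CC[C@@]1(C)C(CC[C@H]2[C@]3(C)CC[C@H](O[Si](CC)(CC)CC)C(C)(C)O[C@H]3CC[C@@]2(C)O)=C(C)CC[C@H]1O[Si](CC)(CC)CC | intermediate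
32 | (3R)-allylic alcohol from 31 [(3R)-3-hydroxy-4-methylpent-4-en-1-yl arm] | C=C(C)[C@H](O)CC[C@@]1(C)C(CC[C@H]2[C@]3(C)CC[C@H](O[Si](CC)(CC)CC)C(C)(C)O[C@H]3CC[C@@]2(C)O)=C(C)CC[C@H]1O[Si](CC)(CC)CC | intermediate
33 | (3R)-allylic methanesulfonate of 32 | C=C(C)[C@H](OS(C)(=O)=O)CC[C@@]1(C)C(CC[C@H]2[C@]3(C)CC[C@H](O[Si](CC)(CC)CC)C(C)(C)O[C@H]3CC[C@@]2(C)O)=C(C)CC[C@H]1O[Si](CC)(CC)CC | intermediate
34 | bis(triethylsilyl) ether of the target [(3S)-hydroperoxide] | C=C(C)[C@@H](OO)CC[C@@]1(C)C(CC[C@H]2[C@]3(C)CC[C@H](O[Si](CC)(CC)CC)C(C)(C)O[C@H]3CC[C@@]2(C)O)=C(C)CC[C@H]1O[Si](CC)(CC)CC | intermediate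
35 | (1R,2S)-3-{2-[(3S,5aS,6S,7R,9aS)-3,7-dihydroxy-2,2,5a,7-tetramethyldecahydro-1-benzoxepin-6-yl]ethyl}-2-[(3S)-3-hydroperoxy-4-methylpent-4-en-1-yl]-2,4-dimethylcyclohex-3-en-1-ol | C=C(C)[C@H](CC[C@@]1(C)C(CC[C@H]2[C@]3(C)CC[C@H](O)C(C)(C)O[C@H]3CC[C@@]2(C)O)=C(C)CC[C@H]1O)OO | target

## Step count and risks

Total step count: 24. Longest linear sequence: 18 steps (steps 1–10, then 17–24); the left half (steps 11–16) is made in parallel.

The three steps most likely to fail:

Step 9. The diene terminus may attack the oxocarbenium ion on the wrong face through a twist-boat transition state, giving the trans ring fusion and so the wrong carbinol epimer. The fallback sets the carbinol by reagent control instead, setting out from 15 (as the mixture of ring-fusion epimers) and coming back at 15. Transthioacetalization of the methyl acetal with ethane-1,2-dithiol and BF3·OEt2 would open the oxane to the dithiolane alcohol F1. Dess–Martin oxidation would give the ketone F2. Corey–Bakshi–Shibata reduction with the (S)-oxazaborolidine and BH3·SMe2, the quaternary carbon acting as the large group, would give the (5R)-alcohol F3. Removal of the dithiolane (MeI, CaCO3, aqueous MeCN) and PPTS in MeOH would then close the methyl lactol acetal again and return 15 as the cis-fused isomer only.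

Step 17. Transmetalation and reductive elimination at the alkenylpalladium flanked by a quaternary carbon and a methyl-bearing carbon may be too slow, so that protodeboronation and β-hydride elimination take over. The fallback joins the halves through an sp–sp2 bond, which tolerates this hindrance, setting out from 25 and coming back at 27. Ozonolysis of the vinyl group of 25 would give the aldehyde F4. Corey–Fuchs homologation (CBr4, PPh3; then n-BuLi) would give the dibromoalkene F5 and then the alkyne F6. Sonogashira coupling of F6 with 15 (Pd(PPh3)4, CuI, iPr2NH) would give the enyne F7. Saturation of the alkyne with diimide (TsNHNH2, NaOAc), which does not touch the tetrasubstituted alkene, would give 27.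

Step 23. The 2-methylallyl mesylate may ionize or be attacked at the alkene terminus, which would scramble the carbinol configuration or move the peroxide to the primary carbon. The fallback uses a protected, more nucleophilic peroxide and a different end-game, setting out from 32 (through the mesylate 33) and coming back at 35. Alkylation of the caesium salt of 2-methoxyprop-2-yl hydroperoxide (CsOH, DMF, 0 °C) with 33 would give the peroxyketal F8. AcOH–THF–H2O would then cleave the peroxyketal and both triethylsilyl ethers in one operation to give 35.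

## Further compounds

F1 | step 9 | (6R)-6-[2-(1,3-dithiolan-2-yl)ethyl]-5-hydroxy-2,6-dimethylcyclohex-1-en-1-yl trifluoromethanesulfonate (C5 epimers) | CC1=C(OS(=O)(=O)C(F)(F)F)[C@](C)(CCC2SCCS2)C(O)CC1
F2 | step 9 | (6S)-6-[2-(1,3-dithiolan-2-yl)ethyl]-2,6-dimethyl-5-oxocyclohex-1-en-1-yl trifluoromethanesulfonate | CC1=C(OS(=O)(=O)C(F)(F)F)[C@](C)(CCC2SCCS2)C(=O)CC1
F3 | step 9 | (5R,6R)-6-[2-(1,3-dithiolan-2-yl)ethyl]-5-hydroxy-2,6-dimethylcyclohex-1-en-1-yl trifluoromethanesulfonate | CC1=C(OS(=O)(=O)C(F)(F)F)[C@](C)(CCC2SCCS2)[C@H](O)CC1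
F4 | step 17 | (3S,5aS,6S,7R,9aS)-3,7-dihydroxy-2,2,5a,7-tetramethyldecahydro-1-benzoxepine-6-carbaldehyde | O=C[C@H]1[C@]2(C)CC[C@H](O)C(C)(C)O[C@H]2CC[C@@]1(C)O
F5 | step 17 | 6-(2,2-dibromoethenyl) analogue of 25 | BrC(Br)=C[C@H]1[C@]2(C)CC[C@H](O)C(C)(C)O[C@H]2CC[C@@]1(C)O
F6 | step 17 | 6-ethynyl analogue of 25 | C#C[C@H]1[C@]2(C)CC[C@H](O)C(C)(C)O[C@H]2CC[C@@]1(C)O
F7 | step 17 | enyne analogue of 27 (ethynediyl in place of the ethane-1,2-diyl link) | COC1CC[C@@]2(C)C(C#C[C@H]3[C@]4(C)CC[C@H](O)C(C)(C)O[C@H]4CC[C@@]3(C)O)=C(C)CC[C@H]2O1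
F8 | step 23 | (3S)-2-methoxyprop-2-yl peroxide of 34 (peroxyketal) | C=C(C)[C@@H](OOC(C)(C)OC)CC[C@@]1(C)C(CC[C@H]2[C@]3(C)CC[C@H](O[Si](CC)(CC)CC)C(C)(C)O[C@H]3CC[C@@]2(C)O)=C(C)CC[C@H]1O[Si](CC)(CC)CC
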